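**Retrosynthetic overview**

1. The quinone is released last from a hydroquinone dimethyl ether. The benzylic C–C bond comes from nickel-catalysed coupling of a benzyl chloride with an alkenylalane made by methylalumination of a homopropargylic alcohol, whose carbinol centre (chain C5, S) is set by phosphoric-acid-catalysed propargylation of an enal.
2. The central C10 unit (chain C5–C12) is geranyl acetate, oxidised at its terminal E-methyl group to a 2-methyl-2-enal.
3. Key disconnection: the oxolane is cut at C2–C3 and at O1–C5 into that enal and the tertiary allylsilane CH2=CH–C(CH3)2–SiMe2Ph. They are joined by a catalytic enantioselective (3+2) annulation in which the ring closes when the aldehyde oxygen captures the tertiary carbon; the C4–Si bond is then oxidised to C4–OH with retention.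
4. Enabling feature: in the oxolane, O1 lies between the quaternary carbon C5 (two methyl groups) and the allylic carbon C2, and the hydroxyl sits on C4 next to C5. C5 can therefore carry the positive charge of a β-silyl (siliranium) cation, C4 can carry silicon as a masked hydroxyl, and O1 with C2 can come from an aldehyde C=O.
5. Ring order: the benzene ring is bought, the oxolane is the only ring built (step 4), and the quinone ring is unveiled in the last step.

Key step: step 4

Assumption: the (S)-oxazaborolidine–AlBr3 complex is taken to expose the Si face of a formyl group bound through boron and a formyl C–H···O contact, and (S)-TRIP to direct propargyl transfer to the Si face of an enal; both catalysts are available as either enantiomer.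

**Route**

Step 1
Reactants: 1 geranyl acetate
Product: 2 (2E,6E)-8-hydroxy-3,7-dimethylocta-2,6-dien-1-yl acetate
Conditions: SeO2 (cat.), t-BuOOH, salicylic acid (cat.), CH2Cl2, rt
Reagents that add atoms: selenium dioxide, O=[Se]=O (catalytic oxygen carrier); tert-butyl hydroperoxide, CC(C)(C)OO (terminal oxygen source)
Why: Selenium dioxide allylic oxidation (ene reaction then 2,3-sigmatropic shift) should hydroxylate the E-methyl group of the terminal, more electron-rich alkene, since the other alkene is deactivated by the allylic acetate.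

Step 2
Reactants: 2 (2E,6E)-8-hydroxy-3,7-dimethylocta-2,6-dien-1-yl acetate
Product: 3 (2E,6E)-3,7-dimethyl-8-oxoocta-2,6-dien-1-yl acetate
Conditions: MnO2, CH2Cl2, rt
Reagents that add atoms: none
Why: Oxidation of an allylic alcohol with MnO2 should give the 2-methyl-2-enal without E/Z isomerisation and without touching the acetate.

Step 3
Reactants: 4 1-chloro-3-methylbut-2-ene (prenyl chloride); 5 dimethyl(phenyl)(4,4,5,5-tetramethyl-1,3,2-dioxaborolan-2-yl)silane
Product: 6 dimethyl(2-methylbut-3-en-2-yl)(phenyl)silane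
Conditions: CuCl (5 mol %), 1,3-bis(2,4,6-trimethylphenyl)imidazolium chloride (6 mol %), NaOMe (1.5 equiv), THF, 0 °C to rt
Reagents that add atoms: none
Why: Copper-catalysed γ-selective (SN2') allylic substitution with a silylboronate, in which methoxide activates the Si–B bond and the silylcopper species attacks the disubstituted terminus, should give the tertiary allylsilane, as known for γ,γ-disubstituted allylic electrophiles.

Step 4
Reactants: 3 (2E,6E)-3,7-dimethyl-8-oxoocta-2,6-dien-1-yl acetate; 6 dimethyl(2-methylbut-3-en-2-yl)(phenyl)silane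
Product: 7 (2E,6E)-7-[(2S,4S)-4-[dimethyl(phenyl)silyl]-5,5-dimethyloxolan-2-yl]-3-methylocta-2,6-dien-1-yl acetate
Conditions: 6 (1.5 equiv), (S)-3,3-diphenyl-1-(2-methylphenyl)tetrahydro-1H,3H-pyrrolo[1,2-c][1,3,2]oxazaborole (20 mol %), AlBr3 (16 mol %), CH2Cl2, −78 to −40 °C
Reagents that add atoms: none
Why: Proposed new method: the aprotic chiral boron Lewis acid binds the formyl group of 3, the vinyl terminus of 6 adds anti to silicon (anti-SE2') to the open Si face of the carbonyl carbon, silicon bridges onto the secondary carbon, and the boron-bound alkoxide captures the tertiary end of the siliranium ion, which forms the O–C(CH3)2 bond, closes the oxolane and releases the catalyst; the closest known reaction types are the BF3- or SnCl4-promoted (3+2) annulation of aldehydes with allylsilanes bearing hindered silyl groups, the Sc(OTf)3–pybox-catalysed enantioselective annulations of allyl- and allenylsilanes with chelating 1,2-dicarbonyl compounds, and oxazaborolidinium-catalysed enantioselective 1,2-additions to aldehydes. The ring closes by 5-endo opening of the three-membered siliranium ion at its tertiary carbon, the regiochemistry being fixed by the gem-dimethyl group. C2 of the oxolane is set by the catalyst (Si-face attack gives 2S), and C4 follows from an antiperiplanar open transition state in which the Lewis-acid-bound oxygen points away from the silane and the aldehyde hydrogen faces the CMe2Si group, which places the alkenyl group cis to silicon (4S); cis is also expected to be the more stable 2,4-arrangement. The step needs 1,2- over 1,4-addition (secured by the 2-methyl-2-enal and the hard boron Lewis acid), ring closure over Hosomi–Sakurai desilylation (secured by the weakly nucleophilic medium, the hindered phenyldimethylsilyl group, the low temperature and the tertiary cation created by the silyl shift), and survival of the allylic acetate (low temperature).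

Step 5
Reactants: 7 (2E,6E)-7-[(2S,4S)-4-[dimethyl(phenyl)silyl]-5,5-dimethyloxolan-2-yl]-3-methylocta-2,6-dien-1-yl acetate
Product: 9 (2E,6E)-7-[(2S,4S)-4-hydroxy-5,5-dimethyloxolan-2-yl]-3-methylocta-2,6-dien-1-ol, via silyl alcohol 8 (not isolated)
Conditions: K2CO3 (cat.), MeOH, rt, then evaporation; t-BuOOH, KH, Bu4NF, DMF, 70 °C
Reagents that add atoms: tert-butyl hydroperoxide, CC(C)(C)OO
Why: Methanolysis of the acetate followed by Tamao–Fleming oxidation under basic, electrophile-free conditions (hydroperoxide attack at silicon, then aryl and alkyl 1,2-shifts from silicon to oxygen) should convert C–Si into C–OH with retention at C4 and leave the trisubstituted alkenes untouched.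

Step 6
Reactants: 9 (2E,6E)-7-[(2S,4S)-4-hydroxy-5,5-dimethyloxolan-2-yl]-3-methylocta-2,6-dien-1-ol
Product: 10 (2E,6E)-7-[(2S,4S)-4-hydroxy-5,5-dimethyloxolan-2-yl]-3-methylocta-2,6-dienal
Conditions: MnO2, CH2Cl2, rt
Reagents that add atoms: none
Why: MnO2 oxidises only the primary allylic alcohol, so the secondary ring hydroxyl should remain and the E-enal should form without isomerisation.

Step 7
Reactants: 10 (2E,6E)-7-[(2S,4S)-4-hydroxy-5,5-dimethyloxolan-2-yl]-3-methylocta-2,6-dienal
Product: 11 (2E,6E)-7-[(2S,4S)-5,5-dimethyl-4-(triethylsilyloxy)oxolan-2-yl]-3-methylocta-2,6-dienal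
Conditions: Et3SiCl, imidazole, DMAP (cat.), DMF, rt
Reagents that add atoms: chlorotriethylsilane, CC[Si](Cl)(CC)CC
Why: Silylation of the ring hydroxyl masks it so that only the chain C5 hydroxyl is acetylated later.

Step 8
Reactants: 11 (2E,6E)-7-[(2S,4S)-5,5-dimethyl-4-(triethylsilyloxy)oxolan-2-yl]-3-methylocta-2,6-dienal; 12 4,4,5,5-tetramethyl-2-(propa-1,2-dien-1-yl)-1,3,2-dioxaborolane
Product: 13 (4S,5E,9E)-10-[(2S,4S)-5,5-dimethyl-4-(triethylsilyloxy)oxolan-2-yl]-6-methylundeca-5,9-dien-1-yn-4-ol
Conditions: (S)-TRIP [(S)-3,3'-bis(2,4,6-triisopropylphenyl)-1,1'-binaphthyl-2,2'-diyl hydrogen phosphate] (10 mol %), 4 Å molecular sieves, toluene, −20 °C to rt; aqueous work-up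
Reagents that add atoms: none
Why: Chiral phosphoric-acid-catalysed propargylboration through a closed six-membered SE2' transition state should deliver the propargyl group to the Si face of the enal (1,2-addition) and set the 4S carbinol centre.

Step 9
Reactants: 14 4-methoxy-2-methylphenol
Product: 15 2-hydroxy-5-methoxy-3-methylbenzaldehyde
Conditions: MgCl2, Et3N, paraformaldehyde, MeCN, reflux
Reagents that add atoms: formaldehyde (as paraformaldehyde), C=O
Why: Casnati–Skattebøl ortho-formylation of the magnesium phenoxide should occur at the only free ortho position.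

Step 10
Reactants: 15 2-hydroxy-5-methoxy-3-methylbenzaldehyde
Product: 16 2,5-dimethoxy-3-methylbenzaldehyde
Conditions: MeI, K2CO3, DMF, rt
Reagents that add atoms: iodomethane, CI
Why: Williamson O-methylation of the phenol.

Step 11
Reactants: 16 2,5-dimethoxy-3-methylbenzaldehyde
Product: 17 (2,5-dimethoxy-3-methylphenyl)methanol
Conditions: NaBH4, MeOH, 0 °C
Reagents that add atoms: none
Why: Hydride reduction of the aldehyde.

Step 12
Reactants: 17 (2,5-dimethoxy-3-methylphenyl)methanol
Product: 18 1-(chloromethyl)-2,5-dimethoxy-3-methylbenzene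
Conditions: SOCl2, CH2Cl2, 0 °C
Reagents that add atoms: thionyl chloride, O=S(Cl)Cl
Why: Chlorination of an electron-rich benzylic alcohol through its chlorosulfite; the chloride is used directly.

Step 13
Reactants: 13 (4S,5E,9E)-10-[(2S,4S)-5,5-dimethyl-4-(triethylsilyloxy)oxolan-2-yl]-6-methylundeca-5,9-dien-1-yn-4-ol; 18 1-(chloromethyl)-2,5-dimethoxy-3-methylbenzene
Product: 20 (2E,5S,6E,10E)-1-(2,5-dimethoxy-3-methylphenyl)-11-[(2S,4S)-5,5-dimethyl-4-(triethylsilyloxy)oxolan-2-yl]-3,7-dimethyldodeca-2,6,10-trien-5-ol, via alkenylalane 19 (not isolated)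
Conditions: Me3Al (3.5 equiv), Cp2ZrCl2 (0.5 equiv), CH2Cl2, 0 °C to rt; volatiles removed; 18, NiCl2(PPh3)2 (5 mol %) pre-reduced with n-BuLi (10 mol %) to zerovalent nickel, THF, rt; aqueous work-up
Reagents that add atoms: trimethylaluminium, C[Al](C)C
Why: Negishi zirconium-catalysed syn-carboalumination places methyl on the internal and aluminium on the terminal alkyne carbon (E geometry), and nickel-catalysed cross-coupling of the alkenylalane with the benzylic chloride should proceed with retention, as known from polyprenyl quinone side-chain syntheses.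

Step 14
Reactants: 20 (2E,5S,6E,10E)-1-(2,5-dimethoxy-3-methylphenyl)-11-[(2S,4S)-5,5-dimethyl-4-(triethylsilyloxy)oxolan-2-yl]-3,7-dimethyldodeca-2,6,10-trien-5-ol
Product: 21 (2E,5S,6E,10E)-1-(2,5-dimethoxy-3-methylphenyl)-11-[(2S,4S)-5,5-dimethyl-4-(triethylsilyloxy)oxolan-2-yl]-3,7-dimethyldodeca-2,6,10-trien-5-yl acetate
Conditions: Ac2O, pyridine, DMAP (cat.), CH2Cl2, 0 °C to rt
Reagents that add atoms: acetic anhydride, CC(=O)OC(C)=O
Why: Acylation of the secondary allylic alcohol at oxygen leaves the C5 configuration unchanged.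

Step 15
Reactants: 21 (2E,5S,6E,10E)-1-(2,5-dimethoxy-3-methylphenyl)-11-[(2S,4S)-5,5-dimethyl-4-(triethylsilyloxy)oxolan-2-yl]-3,7-dimethyldodeca-2,6,10-trien-5-yl acetate
Product: 22 (2E,5S,6E,10E)-1-(2,5-dimethoxy-3-methylphenyl)-11-[(2S,4S)-4-hydroxy-5,5-dimethyloxolan-2-yl]-3,7-dimethyldodeca-2,6,10-trien-5-yl acetate
Conditions: HF·pyridine, pyridine, THF, 0 °C
Reagents that add atoms: none
Why: Buffered fluoride cleavage of the triethylsilyl ether should spare the allylic acetate and the allylic ring ether.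

Step 16
Reactants: 22 (2E,5S,6E,10E)-1-(2,5-dimethoxy-3-methylphenyl)-11-[(2S,4S)-4-hydroxy-5,5-dimethyloxolan-2-yl]-3,7-dimethyldodeca-2,6,10-trien-5-yl acetate
Product: 23 (2E,5S,6E,10E)-11-[(2S,4S)-4-hydroxy-5,5-dimethyloxolan-2-yl]-3,7-dimethyl-1-(5-methyl-3,6-dioxocyclohexa-1,4-dien-1-yl)dodeca-2,6,10-trien-5-yl acetate (CNP0106310.2)
Conditions: (NH4)2Ce(NO3)6 (2.5 equiv), MeCN–H2O (2:1), 0 °C
Reagents that add atoms: water, O
Why: Oxidative demethylation of the hydroquinone dimethyl ether should give the 1,4-benzoquinone quickly at 0 °C, before the alkenes, the acetate or the secondary alcohol react.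

**Compound list**

1 | geranyl acetate, (2E)-3,7-dimethylocta-2,6-dien-1-yl acetate | CC(=O)OC/C=C(\C)CCC=C(C)C | starting material
2 | (2E,6E)-8-hydroxy-3,7-dimethylocta-2,6-dien-1-yl acetate | CC(=O)OC/C=C(\C)CC/C=C(\C)CO | intermediate
3 | (2E,6E)-3,7-dimethyl-8-oxoocta-2,6-dien-1-yl acetate | CC(=O)OC/C=C(\C)CC/C=C(\C)C=O | intermediate
4 | 1-chloro-3-methylbut-2-ene | CC(C)=CCCl | starting material
5 | dimethyl(phenyl)(4,4,5,5-tetramethyl-1,3,2-dioxaborolan-2-yl)silane | C[Si](C)(c1ccccc1)B1OC(C)(C)C(C)(C)O1 | starting material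
6 | dimethyl(2-methylbut-3-en-2-yl)(phenyl)silane | C=CC(C)(C)[Si](C)(C)c1ccccc1 | intermediate
7 | (2E,6E)-7-[(2S,4S)-4-[dimethyl(phenyl)silyl]-5,5-dimethyloxolan-2-yl]-3-methylocta-2,6-dien-1-yl acetate | CC(=O)OC/C=C(\C)CC/C=C(\C)[C@@H]1C[C@H]([Si](C)(C)c2ccccc2)C(C)(C)O1 | intermediate
8 | (2E,6E)-7-[(2S,4S)-4-[dimethyl(phenyl)silyl]-5,5-dimethyloxolan-2-yl]-3-methylocta-2,6-dien-1-ol | OC/C=C(\C)CC/C=C(\C)[C@@H]1C[C@H]([Si](C)(C)c2ccccc2)C(C)(C)O1 | intermediate
9 | (2E,6E)-7-[(2S,4S)-4-hydroxy-5,5-dimethyloxolan-2-yl]-3-methylocta-2,6-dien-1-ol | OC/C=C(\C)CC/C=C(\C)[C@@H]1C[C@H](O)C(C)(C)O1 | intermediate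
10 | (2E,6E)-7-[(2S,4S)-4-hydroxy-5,5-dimethyloxolan-2-yl]-3-methylocta-2,6-dienal | O=C/C=C(\C)CC/C=C(\C)[C@@H]1C[C@H](O)C(C)(C)O1 | intermediate
11 | (2E,6E)-7-[(2S,4S)-5,5-dimethyl-4-(triethylsilyloxy)oxolan-2-yl]-3-methylocta-2,6-dienal | O=C/C=C(\C)CC/C=C(\C)[C@@H]1C[C@H](O[Si](CC)(CC)CC)C(C)(C)O1 | intermediate
12 | 4,4,5,5-tetramethyl-2-(propa-1,2-dien-1-yl)-1,3,2-dioxaborolane | C=C=CB1OC(C)(C)C(C)(C)O1 | starting material
13 | (4S,5E,9E)-10-[(2S,4S)-5,5-dimethyl-4-(triethylsilyloxy)oxolan-2-yl]-6-methylundeca-5,9-dien-1-yn-4-ol | O[C@H](/C=C(\C)CC/C=C(\C)[C@@H]1C[C@H](O[Si](CC)(CC)CC)C(C)(C)O1)CC#C | intermediate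
14 | 4-methoxy-2-methylphenol | Cc1cc(OC)ccc1O | starting material
15 | 2-hydroxy-5-methoxy-3-methylbenzaldehyde | O=Cc1cc(OC)cc(C)c1O | intermediate
16 | 2,5-dimethoxy-3-methylbenzaldehyde | O=Cc1cc(OC)cc(C)c1OC | intermediate
17 | (2,5-dimethoxy-3-methylphenyl)methanol | OCc1cc(OC)cc(C)c1OC | intermediate
18 | 1-(chloromethyl)-2,5-dimethoxy-3-methylbenzene | ClCc1cc(OC)cc(C)c1OC | intermediate
19 | [(1E,4S,5E,9E)-4-(dimethylalumanyloxy)-2,6-dimethyl-10-[(2S,4S)-5,5-dimethyl-4-(triethylsilyloxy)oxolan-2-yl]undeca-1,5,9-trien-1-yl]dimethylalumane | C[Al](C)O[C@H](/C=C(\C)CC/C=C(\C)[C@@H]1C[C@H](O[Si](CC)(CC)CC)C(C)(C)O1)C/C(C)=C/[Al](C)C | intermediate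
20 | (2E,5S,6E,10E)-1-(2,5-dimethoxy-3-methylphenyl)-11-[(2S,4S)-5,5-dimethyl-4-(triethylsilyloxy)oxolan-2-yl]-3,7-dimethyldodeca-2,6,10-trien-5-ol | O[C@H](/C=C(\C)CC/C=C(\C)[C@@H]1C[C@H](O[Si](CC)(CC)CC)C(C)(C)O1)C/C(C)=C/Cc1cc(OC)cc(C)c1OC | intermediate
21 | (2E,5S,6E,10E)-1-(2,5-dimethoxy-3-methylphenyl)-11-[(2S,4S)-5,5-dimethyl-4-(triethylsilyloxy)oxolan-2-yl]-3,7-dimethyldodeca-2,6,10-trien-5-yl acetate | CC(=O)O[C@H](/C=C(\C)CC/C=C(\C)[C@@H]1C[C@H](O[Si](CC)(CC)CC)C(C)(C)O1)C/C(C)=C/Cc1cc(OC)cc(C)c1OC | intermediate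
22 | (2E,5S,6E,10E)-1-(2,5-dimethoxy-3-methylphenyl)-11-[(2S,4S)-4-hydroxy-5,5-dimethyloxolan-2-yl]-3,7-dimethyldodeca-2,6,10-trien-5-yl acetate | CC(=O)O[C@H](/C=C(\C)CC/C=C(\C)[C@@H]1C[C@H](O)C(C)(C)O1)C/C(C)=C/Cc1cc(OC)cc(C)c1OC | intermediate
23 | (2E,5S,6E,10E)-11-[(2S,4S)-4-hydroxy-5,5-dimethyloxolan-2-yl]-3,7-dimethyl-1-(5-methyl-3,6-dioxocyclohexa-1,4-dien-1-yl)dodeca-2,6,10-trien-5-yl acetate | CC(=O)O[C@H](/C=C(\C)CC/C=C(\C)[C@@H]1C[C@H](O)C(C)(C)O1)C/C(C)=C/CC1=CC(=O)C=C(C)C1=O | target

**Step count**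

Total step count: 16. Longest linear sequence: 11 steps (steps 1, 2, 4, 5, 6, 7, 8, 13, 14, 15, 16, from geranyl acetate).

**Steps most likely to fail**

Step 4 (proposed method). The annulation may be outrun by Hosomi–Sakurai desilylation, a racemic background reaction may erode the enantiomeric purity, or the facial and cis/trans selectivity may be poor. The fallback builds the same oxolane from aldehyde 3 by known chemistry and returns to the route at diol 9. Brown allylation of 3 with (−)-B-allyldiisopinocampheylborane (Et2O, −78 °C; NaOH, H2O2), which attacks the Si face, should give the homoallylic alcohol (2E,6E,8S)-8-hydroxy-3,7-dimethylundeca-2,6,10-trien-1-yl acetate F1. Cross-metathesis of F1 with 2-methylbut-2-ene (second-generation Grubbs catalyst, CH2Cl2, 40 °C) should give the prenyl carbinol (2E,6E,8S)-8-hydroxy-3,7,11-trimethyldodeca-2,6,10-trien-1-yl acetate F2, which is also the desilylation by-product expected from step 4. Shi epoxidation of the terminal, most electron-rich alkene with the L-fructose-derived enantiomer of the Shi ketone (KHSO5, K2CO3 buffer, MeCN–dimethoxymethane, 0 °C, stopped at partial conversion to protect the other alkenes) should give the epoxy alcohol (2E,6E,8S)-9-[(2S)-3,3-dimethyloxiran-2-yl]-8-hydroxy-3,7-dimethylnona-2,6-dien-1-yl acetate F3. Camphorsulfonic acid (CH2Cl2, 0 °C) then forms the same O–C(CH3)2 bond by 5-endo opening of the epoxide at its tertiary carbon and should give the hydroxy oxolane (2E,6E)-7-[(2S,4S)-4-hydroxy-5,5-dimethyloxolan-2-yl]-3-methylocta-2,6-dien-1-yl acetate F4. Methanolysis (K2CO3, MeOH) gives 9.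

Step 5. Protodesilylation, or ring opening of the β-silyl ether under the basic fluoride conditions, may compete with oxidation of the hindered C–Si bond. The fallback sets out from 7 and uses silicon as a leaving group instead of an oxygen precursor. BF3·OEt2 (CH2Cl2, −20 °C) should ionise the tertiary C–O bond and expel the β-silyl group (acid-promoted Peterson-type elimination), returning the prenyl carbinol F2 with the carbinol centre from step 4 intact. F2 is then carried through F3 and F4 to 9 as described for step 4; no new compound is made.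

Step 13. Carbometalation of the alkoxide-bearing alkyne may be sluggish, or protonolysis and homocoupling may intervene in the nickel step. The fallback sets out from 13 and 18, separates the two events, reverses the polarity of the coupling, and returns at 20. Carboalumination of 13 followed by iodinolysis (I2, THF, −30 °C) should give the vinyl iodide (1E,4S,5E,9E)-1-iodo-2,6-dimethyl-10-[(2S,4S)-5,5-dimethyl-4-(triethylsilyloxy)oxolan-2-yl]undeca-1,5,9-trien-4-ol F5. Zinc insertion into 18 (Zn dust, LiCl, THF) should give (2,5-dimethoxy-3-methylbenzyl)zinc chloride F6. Negishi coupling of F5 with F6 (Pd(PPh3)4, THF, rt) gives 20.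

**Further compounds**

F1 | step 4 | (2E,6E,8S)-8-hydroxy-3,7-dimethylundeca-2,6,10-trien-1-yl acetate | CC(=O)OC/C=C(\C)CC/C=C(\C)[C@@H](O)CC=C
F2 | step 4 | (2E,6E,8S)-8-hydroxy-3,7,11-trimethyldodeca-2,6,10-trien-1-yl acetate | CC(=O)OC/C=C(\C)CC/C=C(\C)[C@@H](O)CC=C(C)C
F3 | step 4 | (2E,6E,8S)-9-[(2S)-3,3-dimethyloxiran-2-yl]-8-hydroxy-3,7-dimethylnona-2,6-dien-1-yl acetate | CC(=O)OC/C=C(\C)CC/C=C(\C)[C@@H](O)C[C@@H]1OC1(C)C
F4 | step 4 | (2E,6E)-7-[(2S,4S)-4-hydroxy-5,5-dimethyloxolan-2-yl]-3-methylocta-2,6-dien-1-yl acetate | CC(=O)OC/C=C(\C)CC/C=C(\C)[C@@H]1C[C@H](O)C(C)(C)O1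
F0 | step 5 | none | none
F5 | step 13 | (1E,4S,5E,9E)-1-iodo-2,6-dimethyl-10-[(2S,4S)-5,5-dimethyl-4-(triethylsilyloxy)oxolan-2-yl]undeca-1,5,9-trien-4-ol | O[C@H](/C=C(\C)CC/C=C(\C)[C@@H]1C[C@H](O[Si](CC)(CC)CC)C(C)(C)O1)C/C(C)=C/I
F6 | step 13 | (2,5-dimethoxy-3-methylbenzyl)zinc chloride | Cl[Zn]Cc1cc(OC)cc(C)c1OC
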